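**Retrosynthetic overview**
- The target is disconnected first at C7–H: chelation-controlled reduction of an (S)-α-aryloxy aryl ketone, with the E-propenyl group coming from an allyl group by late alkene isomerization.
- The aryl–C7 bond is disconnected to a light-driven para acyl shift (photo-Fries) of the 2,6-dimethoxyphenyl ester of an (S)-2-aryloxypropanoic acid; the free phenol appears in the same event.
- The ester comes from the acid and 2,6-dimethoxyphenol.
- The C8–O bond comes from SN2 displacement (inversion) of (R)-2-chloropropanoic acid by 4-allyl-2,6-dimethoxyphenoxide; this is the only bought stereocentre.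
- No ring is formed; both benzene rings are bought.

Assumption: (R)-2-chloropropanoic acid (≥98% ee), 4-allyl-2,6-dimethoxyphenol and 2,6-dimethoxyphenol are catalogue chemicals; the target read from the SMILES is the erythro isomer, (1R,2S) by CIP (C7 = R, C8 = S).

**Route**

Step 1
Reactants: 1 (R)-2-chloropropanoic acid; 2 4-allyl-2,6-dimethoxyphenol
Product: 3 (S)-2-(4-allyl-2,6-dimethoxyphenoxy)propanoic acid
Conditions: NaH (2.3 equiv), THF–DMF (4:1), 0 → 60 °C; then cold 1 M HCl
Reagents that add atoms: none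
Why: Williamson-type SN2 displacement of chloride by the phenoxide on the α-chloro carboxylate goes with inversion (R → S), and the carboxylate form blocks enolization, so C8 is taken directly from the bought stereocentre.

Step 2
Reactants: 3 (S)-2-(4-allyl-2,6-dimethoxyphenoxy)propanoic acid; 4 2,6-dimethoxyphenol
Product: 5 2,6-dimethoxyphenyl (S)-2-(4-allyl-2,6-dimethoxyphenoxy)propanoate
Conditions: DCC (1.1 equiv), DMAP (5 mol%), CH2Cl2, 0 °C → rt
Reagents that add atoms: none
Why: Steglich esterification acylates even this hindered phenol, and an α-aryloxy acid has no oxazolone pathway, so with catalytic DMAP at 0 °C the C8 centre is not touched.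

Step 3
Reactants: 5 2,6-dimethoxyphenyl (S)-2-(4-allyl-2,6-dimethoxyphenoxy)propanoate
Product: 7 (S)-2-(4-allyl-2,6-dimethoxyphenoxy)-1-(4-hydroxy-3,5-dimethoxyphenyl)propan-1-one, via 4-acylcyclohexa-2,5-dienone tautomer 6 (not isolated)
Conditions: hν (275–280 nm UV-LED, FEP flow coil), degassed MeCN (0.02 M), trans-piperylene (0.1 M), 20 °C; run to about 70% conversion, recovered 5 recycled
Reagents that add atoms: none
Why: Proposed new method: a para-selective photo-Fries rearrangement of a di-ortho-blocked (2,6-dimethoxyphenyl) ester of an enantiopure α-aryloxy acid, used as a protecting-group-free C-acylation; S1 excitation of the aryl ester homolyses the ArO–C(O) bond to a caged aryloxyl/acyl radical pair that can recombine productively only at the free para carbon, giving dienone 6, which tautomerizes to phenol 7; C8 is never a radical centre, so its configuration is kept as long as cage recombination (ns) outruns decarbonylation of the acyl radical (µs), and the diene, transparent at 280 nm, quenches the triplet of 7 to suppress its β-aryl ether photocleavage; the closest known reaction type is the photo-Fries rearrangement of 2,6-dialkylphenyl esters to 4-acylphenols.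

Step 4
Reactants: 7 (S)-2-(4-allyl-2,6-dimethoxyphenoxy)-1-(4-hydroxy-3,5-dimethoxyphenyl)propan-1-one
Product: 8 (S)-1-(4-hydroxy-3,5-dimethoxyphenyl)-2-[2,6-dimethoxy-4-((E)-prop-1-enyl)phenoxy]propan-1-one
Conditions: [CpRu(MeCN)(κ2-P,N-iPr2P(4-tBu-1-methylimidazol-2-yl))]PF6 (2 mol%), acetone, 40 °C
Reagents that add atoms: none
Why: Ru-catalysed one-position alkene isomerization moves the allyl double bond into conjugation with the arene and this bifunctional catalyst is expected to give the E isomer almost exclusively, while the neutral conditions leave the C8–H next to the ketone alone.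

Step 5
Reactants: 8 (S)-1-(4-hydroxy-3,5-dimethoxyphenyl)-2-[2,6-dimethoxy-4-((E)-prop-1-enyl)phenoxy]propan-1-one
Product: 9 (1R,2S)-1-(4-hydroxy-3,5-dimethoxyphenyl)-2-[2,6-dimethoxy-4-((E)-prop-1-enyl)phenoxy]propan-1-ol (target)
Conditions: Zn(BH4)2 (2.0 equiv, 0.15 M stock solution in Et2O), Et2O–CH2Cl2 (2:1), −20 → 0 °C; sat. aq NH4Cl
Reagents that add atoms: none
Why: Chelation-controlled (Cram chelate) hydride reduction: Zn2+ bridges the carbonyl oxygen and the C8 aryloxy oxygen and hydride enters from the face of the C8–H, anti to the C8 methyl, so the (S)-C8 centre sets C7 as R (erythro); the conjugated internal alkene is not hydroborated at or below 0 °C.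

**Compound list**
1 | (R)-2-chloropropanoic acid | C[C@@H](Cl)C(=O)O | starting material
2 | 4-allyl-2,6-dimethoxyphenol | C=CCc1cc(OC)c(O)c(OC)c1 | starting material
3 | (S)-2-(4-allyl-2,6-dimethoxyphenoxy)propanoic acid | C[C@H](Oc1c(OC)cc(CC=C)cc1OC)C(=O)O | intermediate
4 | 2,6-dimethoxyphenol | COc1cccc(OC)c1O | starting material
5 | 2,6-dimethoxyphenyl (S)-2-(4-allyl-2,6-dimethoxyphenoxy)propanoate | C[C@H](Oc1c(OC)cc(CC=C)cc1OC)C(=O)Oc1c(OC)cccc1OC | intermediate
6 | 4-[(S)-2-(4-allyl-2,6-dimethoxyphenoxy)propanoyl]-2,6-dimethoxycyclohexa-2,5-dien-1-one (4-acylcyclohexa-2,5-dienone tautomer) | C[C@H](Oc1c(OC)cc(CC=C)cc1OC)C(=O)C1C=C(OC)C(=O)C(OC)=C1 | intermediate (not isolated)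
7 | (S)-2-(4-allyl-2,6-dimethoxyphenoxy)-1-(4-hydroxy-3,5-dimethoxyphenyl)propan-1-one | C[C@H](Oc1c(OC)cc(CC=C)cc1OC)C(=O)c1cc(OC)c(O)c(OC)c1 | intermediate
8 | (S)-1-(4-hydroxy-3,5-dimethoxyphenyl)-2-[2,6-dimethoxy-4-((E)-prop-1-enyl)phenoxy]propan-1-one | C[C@H](Oc1c(OC)cc(/C=C/C)cc1OC)C(=O)c1cc(OC)c(O)c(OC)c1 | intermediate
9 | (1R,2S)-1-(4-hydroxy-3,5-dimethoxyphenyl)-2-[2,6-dimethoxy-4-((E)-prop-1-enyl)phenoxy]propan-1-ol | C/C=C/c1cc(OC)c(O[C@@H](C)[C@H](O)c2cc(OC)c(O)c(OC)c2)c(OC)c1 | target

**Step count and risks**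

Total step count: 5. Longest linear sequence: 5 (from 1 or 2 to 9).

Most likely to fail, first: step 1. The phenoxide is flanked by two methoxy groups and attacks a secondary carbon next to a carboxylate, so conversion may be low and some enantiopurity may be lost. The fallback sets out from 2 and comes back at 3. It is a Mitsunobu etherification of 2 with methyl (R)-lactate F1 (PPh3, DIAD, THF, 0 °C → rt, inversion at carbon) to give methyl (S)-2-(4-allyl-2,6-dimethoxyphenoxy)propanoate F2. Saponification of F2 (LiOH, THF–H2O, 0 °C) then gives 3.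

Most likely to fail, second: step 3, the proposed new step. Para recombination in the solvent cage may be inefficient, giving 2,6-dimethoxyphenol and decarbonylated material instead. Ketone 7 absorbs more strongly than 5 and can photocleave at its β-aryl ether bond if triplet quenching is incomplete. Any ketene pathway would also racemize recovered 5, so its ee should be checked before recycling. The fallback uses known chemistry, sets out from 3 and comes back at 7:
- Acid 3 is converted (MeNH(OMe)·HCl, EDC, HOBt, N-methylmorpholine, CH2Cl2, 0 °C) into (S)-2-(4-allyl-2,6-dimethoxyphenoxy)-N-methoxy-N-methylpropanamide F3.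
- Bought 4-bromo-2,6-dimethoxyphenol F4 is silylated (TBSCl, imidazole, DMF) to (4-bromo-2,6-dimethoxyphenoxy)(tert-butyl)dimethylsilane F5.
- Bromine–lithium exchange on F5 (n-BuLi, THF, −78 °C) gives [4-(tert-butyldimethylsilyloxy)-3,5-dimethoxyphenyl]lithium F6.
- F6 is added to F3 at −78 °C to give (S)-2-(4-allyl-2,6-dimethoxyphenoxy)-1-[4-(tert-butyldimethylsilyloxy)-3,5-dimethoxyphenyl]propan-1-one F7.
- Buffered desilylation of F7 (TBAF, AcOH, THF, 0 °C) gives 7.

Most likely to fail, third: step 5. The free phenol is converted into a zinc phenoxide, which makes the para-acyl group a poor electrophile and may disturb the chelate, so the reduction could be slow or give a low erythro:threo ratio. The fallback gives up the protecting-group-free reduction, sets out from 8 and comes back at 9: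
- Ketone 8 is silylated (TBSCl, imidazole, DMF) to (S)-1-[4-(tert-butyldimethylsilyloxy)-3,5-dimethoxyphenyl]-2-[2,6-dimethoxy-4-((E)-prop-1-enyl)phenoxy]propan-1-one F8.
- This neutral α-aryloxy ketone is reduced under the same chelation control (Zn(BH4)2, Et2O, −20 °C) to (1R,2S)-1-[4-(tert-butyldimethylsilyloxy)-3,5-dimethoxyphenyl]-2-[2,6-dimethoxy-4-((E)-prop-1-enyl)phenoxy]propan-1-ol F9.
- Desilylation of F9 (TBAF, AcOH, THF, 0 °C) gives 9.

**Further compounds**
F1 | step 1 | methyl (R)-lactate (bought) | C[C@@H](O)C(=O)OC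
F2 | step 1 | methyl (S)-2-(4-allyl-2,6-dimethoxyphenoxy)propanoate | C[C@H](Oc1c(OC)cc(CC=C)cc1OC)C(=O)OC
F3 | step 3 | (S)-2-(4-allyl-2,6-dimethoxyphenoxy)-N-methoxy-N-methylpropanamide | C[C@H](Oc1c(OC)cc(CC=C)cc1OC)C(=O)N(C)OC
F4 | step 3 | 4-bromo-2,6-dimethoxyphenol (bought) | COc1cc(Br)cc(OC)c1O
F5 | step 3 | (4-bromo-2,6-dimethoxyphenoxy)(tert-butyl)dimethylsilane | COc1cc(Br)cc(OC)c1O[Si](C)(C)C(C)(C)C
F6 | step 3 | [4-(tert-butyldimethylsilyloxy)-3,5-dimethoxyphenyl]lithium | [Li]c1cc(OC)c(O[Si](C)(C)C(C)(C)C)c(OC)c1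
F7 | step 3 | (S)-2-(4-allyl-2,6-dimethoxyphenoxy)-1-[4-(tert-butyldimethylsilyloxy)-3,5-dimethoxyphenyl]propan-1-one | C[C@H](Oc1c(OC)cc(CC=C)cc1OC)C(=O)c1cc(OC)c(O[Si](C)(C)C(C)(C)C)c(OC)c1
F8 | step 5 | (S)-1-[4-(tert-butyldimethylsilyloxy)-3,5-dimethoxyphenyl]-2-[2,6-dimethoxy-4-((E)-prop-1-enyl)phenoxy]propan-1-one | C[C@H](Oc1c(OC)cc(/C=C/C)cc1OC)C(=O)c1cc(OC)c(O[Si](C)(C)C(C)(C)C)c(OC)c1
F9 | step 5 | (1R,2S)-1-[4-(tert-butyldimethylsilyloxy)-3,5-dimethoxyphenyl]-2-[2,6-dimethoxy-4-((E)-prop-1-enyl)phenoxy]propan-1-ol | C[C@H](Oc1c(OC)cc(/C=C/C)cc1OC)[C@H](O)c1cc(OC)c(O[Si](C)(C)C(C)(C)C)c(OC)c1
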